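## The problem

The target (30) is a bicyclo[3.3.1]nonane-2,4,9-trione. Ring A (C1–C2–C3–C4–C5–C9) is an enolised β-diketone carrying a 3-hydroxybenzoyl group on C3; ring B (C1–C8–C7–C6–C5–C9) holds the gem-dimethyl carbon C6, the prenylated methine C7 and the methylene C8; the rings share the bridging ketone C9 and the bridgeheads C1 (geranyl) and C5 (prenyl). These locants are used for the same atoms in every intermediate.

A synthesis must join two six-membered rings through three common atoms while making C1, C5 and C6 fully substituted, with C5 and C6 adjacent and C9 between two quaternary carbons.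

There are three stereocentres, (1S,5S,7S) with these locants. C1 and C5 are locked to each other by the one-carbon bridge, so only their common absolute sense must be chosen. C7 carries its prenyl group endo, on the face of ring B spanned by the C2–C3–C4 bridge. This is the more crowded orientation and cannot be reached by equilibration, but the folded bicycle can dictate it if hydrogen is delivered to a trigonal C7 from the open exo face.

The four trisubstituted alkenes of the side chains rule out hydrogenation, peracids, ozone and strong protic or Lewis acids. The acylated β-diketone is a vinylogous acid open to retro-Claisen cleavage, and the phenol is oxidisable, so both should appear late and masked.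

The feature that invites the key step is the triad C9–C5–C6. C5 is α and C6 is β to the C9 carbonyl carbon (C5–C6 is the α,β bond), and C6 is also α to C7, where a carbonyl can be placed temporarily. Closing C6 onto C9 gives a cyclopropane with an oxygen donor on C9 and acceptors on C6; cleaving that same C6–C9 bond heterolytically returns C9 as a ketone and leaves C5–C6 as a bond of ring B.

C2 and C9 are both oxygenated and flank C1, the pattern of a Birch-reduced 1,3-dimethoxyarene. A cyclohexadiene dialkylated at that carbon has a mirror plane through C1 and C4, so its two enol ethers are enantiotopic and one catalyst-controlled event can fix C1 and C5 together.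

## Retrosynthesis

**Unmasking and the C3–aroyl bond.** Target 30 is traced to 29, its C2 methyl enol ether and aryl silyl ether, and 29 is cut at C3–C(=O)Ar into vinylogous ester 24 and acid chloride 27 (from acid 25 through 26). C3 of a 2-methoxy-enone is an sp2 C–H between two activating groups and can be lithiated and acylated. Placing this last keeps the fragile triketone and the electron-rich aryl ketone out of every earlier step. The neighbouring cut (C2–C3 and C3–C4, ring A from a malonyl unit) would demand the whole substituted ring B first. The forward step must metalate C3 without touching C9.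

**The C5–prenyl bond.** 24 is cut to 21 and prenyl bromide 22. C5–H lies between the C4 and C9 carbonyls on a bridgehead that tolerates a pyramidal carbanion, so it can be removed by an amide base once C4 is a carbonyl and C7 is no longer an enolisable ketone. The prenyl group cannot be carried from the start because C5 is the carbon the carbene attacks. The precursor 21 is simpler by one quaternary centre.

**The C4 oxygen.** 21 is traced to enol ether 20 by oxidising the C4 methylene. The C2 enol ether is the unreacted half of the original diene, so oxidation at its allylic carbon gives exactly the regioisomer (methoxy on C2, carbonyl next to C5–H) that the bridgehead alkylation needs. The forward reaction must prefer this ring CH2 over the allylic positions of the side chains.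

**The C7 side chain.** 20 is cut between CH2 and CH= of the C7 prenyl group, giving the exocyclic alkene 17 and 1-bromo-2-methylprop-1-ene 18, joined through borane 19. Hydroboration delivers hydrogen to C7 from the exo face and so sets the endo configuration; the sp3–sp2 coupling then completes the prenyl group. Addition of a prenyl nucleophile to a C7 ketone would give the wrong oxidation level and no control of C7.

**The C7 methylene and the two C6 methyl groups.** 17 comes from diketone 16 by methylenation of C7. 16 is cut at both C6–CH3 bonds: the second methyl goes back to enolate 15 and sulfone 14, the first to the β-keto sulfone 13. An ester on C6 would serve the key step equally, but its carbon would have to be reduced to a methyl group at a neopentyl position beside two ketones, at a cost of about four steps. A phenylsulfonyl group is a spectator to the same bond changes and is the best-documented acceptor for copper/bis(oxazoline) cyclopropanation. It first stabilises the C6 carbanion for one methylation, then leaves as sulfinate and hands over a regiodefined enolate for the other.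

**The key disconnection.** 13 is cut at C5–C6 by way of cyclopropane 12 (bonds C6–C5 and C6–C9) to the achiral α-diazo-β-keto sulfone 11. This removes ring B and both bridgehead stereocentres at once and leaves a monocyclic diene. The forward reaction must select one of two enantiotopic enol ethers, must prefer the enol ether to the geranyl alkenes, and must open the three-membered ring only at C6–C9.

**The diene.** 11 comes by diazo transfer from β-keto sulfone 10, which is cut at the C7–C6 bond into ester 8 and methyl phenyl sulfone 9. 8 is cut at C1–C8 into diene 5 and methyl bromoacetate 6 (through lithium species 7). 5 is cut at C1–CH2 into 1,5-dimethoxycyclohexa-1,4-diene 2 and geranyl bromide 3 (through 4), and 2 is the Birch product of 1,3-dimethoxybenzene 1. Both alkylations occur at the one ring carbon flanked by the two methoxy-bearing carbons, so C1 becomes quaternary without any stereochemical question.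

## Roads not taken

**Alternative 1:** an ester-tethered intramolecular Diels–Alder reaction that cuts C5–C6 and C7–C8. A 2-silyloxydiene (C8=C1–C9=C5) would add across a Z-trisubstituted alkene C6=C7 held by an allylic ester, giving the lactone-fused cyclohexene A1.
- *Merits:* ring B, the vicinal quaternary pair C5/C6 and the C7 stereocentre arise in one suprafacial step, with the C5 and C7 prenyl groups already in place. This is better than the chosen plan, which spends a bridgehead alkylation, two methylations and a hydroboration–coupling on the same atoms.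
- *Weak points:* a fully substituted diene terminus must bond to a trisubstituted, unactivated dienophile, so two adjacent quaternary carbons form in a cycloaddition with no electronic help; the temperatures needed invite ene reactions and 1,5-hydrogen shifts of the prenyl chains. The achiral substrate offers no source of absolute configuration. After the cycloaddition the lactone CH2–O still has to be reduced to a methyl group and all of ring A (C1–C2, C2–C3, C3–C4) is still missing.
- *Comparison:* the chosen plan sets against this a C5–C6 bond formed while C5 is a CH and C6 a carbene carbon, a catalyst that sets the absolute sense, and ring A carbons already present.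

**Alternative 2:** a double Claisen condensation that cuts C2–C3 and C3–C4. The lithium enolate of aryl methyl ketone A3 would open the bridged anhydride A2 and, after activation of the freed carboxylate, acylate again at the same carbon, giving the O-silyl target A4.
- *Merits:* it is the most convergent ending. The aroyl carbon arrives with ring A, so no separate C3 acylation and no enol ether chemistry are needed; in step count from A2 it beats the last four steps of the chosen plan.
- *Weak points:* A2 contains all three stereocentres, both quaternary bridgeheads and the gem-dimethyl group, so the real problem is only moved. A2 is also a ketone flanked by two carboxyl carbons and is prone to decarboxylation and retro-Claisen opening. The second acylation must close a ring between two neopentyl-type carbonyls.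
- *Comparison:* the chosen plan answers with a route that actually creates C1, C5 and C7 from achiral material.

**Alternative 3:** a semipinacol ring expansion that cuts C1–C8. Et2AlCl would open the 2,3-epoxy alcohol A5 at C1 while C8 migrates from the carbinol carbon C9 to C1, giving ketone A6.
- *Merits:* the migration is stereospecific (anti to the breaking C–O bond), and a chiral-pool cyclopentane could supply the gem-dimethyl carbon and the absolute configuration. Both points are more secure than a catalyst-controlled desymmetrisation and a gem-dimethylation by alkylation.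
- *Weak points:* A5 needs a hydrindane with a tertiary carbinol, a quaternary C5 and a tetrasubstituted epoxide bearing the geranyl chain, made in the presence of three other trisubstituted alkenes. The Lewis acid meets those alkenes and a dioxolane. C2 and C4 must then be adjusted and C3 acylated.
- *Comparison:* the chosen plan sets against this a five-step access to its key substrate and no epoxidation among prenyl groups.

Key step: step 6

Assumption: the bis(oxazoline) enantiomer is chosen to select the enol ether that leads to 13, and the route is written for it.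

## Route

Step 1
Reactants: 1 1,3-dimethoxybenzene
Product: 2 1,5-dimethoxycyclohexa-1,4-diene
Conditions: Li, liq. NH3, THF, t-BuOH, −78 °C; NH4Cl quench
Reagents that add atoms: none
Why: Birch reduction; the two methoxy groups direct protonation to C2 and C5 of the arene, so both oxygenated carbons stay sp2 and the unconjugated bis(enol ether) should result.

Step 2
Reactants: 2 1,5-dimethoxycyclohexa-1,4-diene; 3 geranyl bromide
Product: 5 6-[(2E)-3,7-dimethylocta-2,6-dien-1-yl]-1,5-dimethoxycyclohexa-1,4-diene, via cyclohexadienyllithium 4 (not isolated)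
Conditions: t-BuLi, THF, −78 °C; then 3, −78 → 0 °C
Reagents that add atoms: none
Why: Deprotonation at the ring CH2 flanked by the two methoxy-bearing carbons gives a cyclohexadienyl anion that is alkylated at its central carbon by the allylic bromide (SN2 alkylation of a Birch-type anion), keeping the 1,4-diene.

Step 3
Reactants: 5 6-geranyl-1,5-dimethoxycyclohexa-1,4-diene; 6 methyl bromoacetate
Product: 8 methyl 2-[1-geranyl-2,6-dimethoxycyclohexa-2,5-dien-1-yl]acetate, via geranylcyclohexadienyllithium 7 (not isolated)
Conditions: t-BuLi, THF–DMPU, −78 °C; then 6, −78 °C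
Reagents that add atoms: none
Why: The remaining doubly allylic C–H between the methoxy-bearing carbons is removed and the anion is alkylated again at its central carbon by the α-bromo ester (SN2), which makes C1 quaternary; C1 is not stereogenic because its two ring arms are identical.

Step 4
Reactants: 8 methyl 2-[1-geranyl-2,6-dimethoxycyclohexa-2,5-dien-1-yl]acetate; 9 methyl phenyl sulfone
Product: 10 1-[1-geranyl-2,6-dimethoxycyclohexa-2,5-dien-1-yl]-3-(phenylsulfonyl)propan-2-one
Conditions: 9, n-BuLi (2.2 equiv each), THF, −78 → 0 °C; aq. NH4Cl
Reagents that add atoms: none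
Why: Claisen-type acylation of the α-sulfonyl carbanion by the methyl ester; the second equivalent deprotonates the β-keto sulfone as it forms and so prevents a second addition, and the enol ethers are inert to base.

Step 5
Reactants: 10 1-[1-geranyl-2,6-dimethoxycyclohexa-2,5-dien-1-yl]-3-(phenylsulfonyl)propan-2-one
Product: 11 1-diazo-3-[1-geranyl-2,6-dimethoxycyclohexa-2,5-dien-1-yl]-1-(phenylsulfonyl)propan-2-one
Conditions: p-acetamidobenzenesulfonyl azide, Et3N, MeCN, 0 °C → rt
Reagents that add atoms: p-acetamidobenzenesulfonyl azide, CC(=O)Nc1ccc(cc1)S(=O)(=O)N=[N+]=[N-]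
Why: Regitz diazo transfer to the active methylene between the ketone and the sulfone; no other C–H in 10 is acidic enough to react.

Step 6
Reactants: 11 1-diazo-3-[1-geranyl-2,6-dimethoxycyclohexa-2,5-dien-1-yl]-1-(phenylsulfonyl)propan-2-one
Product: 13 1-geranyl-2-methoxy-6-(phenylsulfonyl)bicyclo[3.3.1]non-2-ene-7,9-dione (C1 and C5 as in 30), via donor–acceptor cyclopropane 12 (not isolated)
Conditions: (CuOTf)2·C6H6 (5 mol %), 2,2'-(propane-2,2-diyl)bis(4-isopropyl-4,5-dihydrooxazole) (12 mol %, as the single enantiomer that gives 13), toluene, 50 °C; then PPTS (cat.), THF–H2O, 0 °C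
Reagents that add atoms: water, O
Why: Intramolecular cyclopropanation followed by donor–acceptor cyclopropane fragmentation; the closest known type is the copper/bis(oxazoline)-catalysed asymmetric intramolecular cyclopropanation of α-diazo-β-keto sulfones to bicyclo[3.1.0]hexan-2-ones. CuOTf (monovalent copper) with the ligand turns 11 into an electrophilic copper carbene at C6, which adds to the electron-rich C9=C5 enol ether and forms C6–C5 and C6–C9; the three-atom tether closes the five-membered ring C1–C8–C7–C6–C9 onto the proximal alkene carbon C9, with the three-membered ring C5–C6–C9 cis-fused to it (12). In 12 the C6–C9 bond lies between the methoxy donor and the keto and sulfonyl acceptors, so mild acid ionises it to a C9 oxocarbenium ion and a stabilised C6 carbanion; water adds at C9, methanol leaves, and the six-membered ring C1–C8–C7–C6–C5–C9 remains with C9 as ketone, a net six-ring closure through the distal carbon C5. The zwitterion cannot collapse to a dihydrofuran, because an O–C9 bond from the C7 enolate oxygen would put a double bond at the bridgehead of an oxanorbornene. C1 is set by the ligand, which decides which of the two enantiotopic enol ethers of the achiral substrate is attacked, and C5 follows from C1 because the tether can deliver the carbene only to the diene face on which it sits; C6 is epimerisable and of no consequence. Preference for the enol ether over the geranyl alkenes and allylic C–H bonds rests on its higher nucleophilicity, on the five-ring tether and on the preference of copper carbenes for addition over insertion. Cleavage at C6–C9 and not at C5–C9 is secured by the two acceptors on C6, and the C2 enol ether is kept by using buffered acid at 0 °C.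

Step 7
Reactants: 13 1-geranyl-2-methoxy-6-(phenylsulfonyl)bicyclo[3.3.1]non-2-ene-7,9-dione
Product: 14 1-geranyl-2-methoxy-6-methyl-6-(phenylsulfonyl)bicyclo[3.3.1]non-2-ene-7,9-dione
Conditions: MeI, K2CO3, acetone, rt
Reagents that add atoms: iodomethane, CI
Why: C-alkylation of the β-keto sulfone anion; the methyl group should enter from the convex face anti to C4, but the C6 configuration is erased in the next step.

Step 8
Reactants: 14 1-geranyl-2-methoxy-6-methyl-6-(phenylsulfonyl)bicyclo[3.3.1]non-2-ene-7,9-dione
Product: 16 1-geranyl-2-methoxy-6,6-dimethylbicyclo[3.3.1]non-2-ene-7,9-dione, via lithium enolate 15 (not isolated)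
Conditions: LiC10H8 (2.2 equiv), THF, −78 °C; then MeI, −78 → 0 °C
Reagents that add atoms: iodomethane, CI
Why: Reductive desulfonylation of the α-sulfonyl ketone by two single-electron transfers releases sulfinate and the regiodefined C6=C7 lithium enolate, which is C-methylated in the same flask (reductive alkylation). The keto sulfone accepts electrons far more readily than the hindered dialkyl ketone C9, and no stereocentre is created.

Step 9
Reactants: 16 1-geranyl-2-methoxy-6,6-dimethylbicyclo[3.3.1]non-2-ene-7,9-dione
Product: 17 1-geranyl-2-methoxy-6,6-dimethyl-7-methylidenebicyclo[3.3.1]non-2-en-9-one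
Conditions: Ph3PCH3Br, KOtBu, toluene, 0 → 40 °C
Reagents that add atoms: methyltriphenylphosphonium bromide, C[P+](c1ccccc1)(c1ccccc1)c1ccccc1.[Br-]
Why: Wittig methylenation; the C7 carbonyl has one unsubstituted α-carbon (C8) and an open exo face, whereas C9 sits in the fold between the quaternary C1 and the C5 methine, so the ylide should take C7.

Step 10
Reactants: 17 1-geranyl-2-methoxy-6,6-dimethyl-7-methylidenebicyclo[3.3.1]non-2-en-9-one; 18 1-bromo-2-methylprop-1-ene
Product: 20 1-geranyl-2-methoxy-6,6-dimethyl-7-endo-(3-methylbut-2-en-1-yl)bicyclo[3.3.1]non-2-en-9-one, via B-alkyl-9-BBN adduct 19 (not isolated)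
Conditions: 9-BBN, THF, 0 °C → rt; then 18, Pd(dppf)Cl2 (5 mol %), AsPh3, Cs2CO3, DMF–H2O, 45 °C
Reagents that add atoms: none
Why: Anti-Markovnikov hydroboration of the only 1,1-disubstituted alkene (9-BBN leaves the trisubstituted alkenes and the hindered enol ether alone), then B-alkyl Suzuki–Miyaura coupling with the alkenyl bromide to complete the prenyl group. C7 is set in the hydroboration: the endo face is blocked by the C2–C3–C4 bridge, so boron and hydrogen add from the exo face and the new CH2 group ends endo; C7 is not enolisable afterwards and cannot epimerise.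

Step 11
Reactants: 20 1-geranyl-2-methoxy-6,6-dimethyl-7-endo-prenylbicyclo[3.3.1]non-2-en-9-one
Product: 21 1-geranyl-2-methoxy-6,6-dimethyl-7-endo-prenylbicyclo[3.3.1]non-2-ene-4,9-dione
Conditions: CrO3, 3,5-dimethylpyrazole, CH2Cl2, −20 °C
Reagents that add atoms: chromium trioxide, O=[Cr](=O)=O
Why: Allylic oxidation of the ring CH2 next to the enol ether to the vinylogous ester by the hexavalent chromium–pyrazole complex; the enol ether is the most electron-rich π bond and its ring C4–H bonds are held parallel to the π system, which should favour them over the acyclic allylic positions of the side chains.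

Step 12
Reactants: 21 1-geranyl-2-methoxy-6,6-dimethyl-7-endo-prenylbicyclo[3.3.1]non-2-ene-4,9-dione; 22 prenyl bromide
Product: 24 1-geranyl-2-methoxy-6,6-dimethyl-5,7-bis(3-methylbut-2-en-1-yl)bicyclo[3.3.1]non-2-ene-4,9-dione, via C5 bridgehead lithium species 23 (not isolated)
Conditions: LiN(iPr)2, THF, −78 °C; then 22, −78 → −30 °C
Reagents that add atoms: none
Why: Bridgehead deprotonation α to the C4 carbonyl of the vinylogous ester (bridgehead enolate chemistry of bicyclo[3.3.1]nonane-2,4,9-triones) and SN2 alkylation by the allylic bromide; the bridgehead carbanion cannot invert, so C5 keeps the configuration set in step 6.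

Step 13
Reactants: 25 3-hydroxybenzoic acid
Product: 26 tert-butyldimethylsilyl 3-(tert-butyldimethylsilyloxy)benzoate
Conditions: TBSCl (2.2 equiv), imidazole, DMF, rt
Reagents that add atoms: tert-butyldimethylsilyl chloride, CC(C)(C)[Si](C)(C)Cl
Why: Imidazole-promoted silylation of both the phenol and the carboxylic acid.

Step 14
Reactants: 26 tert-butyldimethylsilyl 3-(tert-butyldimethylsilyloxy)benzoate
Product: 27 3-(tert-butyldimethylsilyloxy)benzoyl chloride
Conditions: (COCl)2, DMF (cat.), CH2Cl2, 0 °C → rt
Reagents that add atoms: oxalyl chloride, O=C(Cl)C(=O)Cl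
Why: Direct conversion of a silyl ester to the acid chloride by the Vilsmeier reagent under neutral conditions; the aryl silyl ether is not affected.

Step 15
Reactants: 24 1-geranyl-2-methoxy-6,6-dimethyl-5,7-diprenylbicyclo[3.3.1]non-2-ene-4,9-dione; 27 3-(tert-butyldimethylsilyloxy)benzoyl chloride
Product: 29 3-[3-(tert-butyldimethylsilyloxy)benzoyl]-1-geranyl-2-methoxy-6,6-dimethyl-5,7-diprenylbicyclo[3.3.1]non-2-ene-4,9-dione, via C3 vinyllithium 28 (not isolated)
Conditions: lithium 2,2,6,6-tetramethylpiperidide (LiTMP), THF, −78 °C; then 27, −78 °C
Reagents that add atoms: none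
Why: α-Lithiation of the vinylogous ester at C3, the only remaining acidic C–H, followed by acylation with the acid chloride; C9 is shielded by two quaternary carbons and the hindered amide base does not add to it.

Step 16
Reactants: 29 3-[3-(tert-butyldimethylsilyloxy)benzoyl]-1-geranyl-2-methoxy-6,6-dimethyl-5,7-diprenylbicyclo[3.3.1]non-2-ene-4,9-dione
Product: 30 (1S,5S,7S)-1-geranyl-2-hydroxy-3-(3-hydroxybenzoyl)-6,6-dimethyl-5,7-diprenylbicyclo[3.3.1]non-2-ene-4,9-dione (target)
Conditions: LiOH, dioxane–H2O, 90 °C; then aq. HCl to pH 3
Reagents that add atoms: lithium hydroxide, [Li+].[OH-]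
Why: Hydroxide adds to C2 of the vinylogous ester and expels methoxide (addition–elimination), and the aryl silyl ether is cleaved by hydroxide at silicon in the same pot; acidification should give the enolised triketone, with the alkenes and all three stereocentres untouched.

## Compound list

1 | 1,3-dimethoxybenzene | COc1cccc(OC)c1 | starting material
2 | 1,5-dimethoxycyclohexa-1,4-diene | COC1=CCC=C(OC)C1 | intermediate
3 | geranyl bromide, (2E)-1-bromo-3,7-dimethylocta-2,6-diene | CC(C)=CCC/C(C)=C/CBr | starting material
4 | (2,6-dimethoxycyclohexa-2,5-dien-1-yl)lithium | [Li]C1C(OC)=CCC=C1OC | intermediate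
5 | 6-[(2E)-3,7-dimethylocta-2,6-dien-1-yl]-1,5-dimethoxycyclohexa-1,4-diene | CC(C)=CCC/C(C)=C/CC1C(OC)=CCC=C1OC | intermediate
6 | methyl bromoacetate | COC(=O)CBr | starting material
7 | (1-geranyl-2,6-dimethoxycyclohexa-2,5-dien-1-yl)lithium | CC(C)=CCC/C(C)=C/CC1([Li])C(OC)=CCC=C1OC | intermediate
8 | methyl 2-[1-geranyl-2,6-dimethoxycyclohexa-2,5-dien-1-yl]acetate | CC(C)=CCC/C(C)=C/CC1(CC(=O)OC)C(OC)=CCC=C1OC | intermediate
9 | methyl phenyl sulfone | CS(=O)(=O)c1ccccc1 | starting material
10 | 1-[1-geranyl-2,6-dimethoxycyclohexa-2,5-dien-1-yl]-3-(phenylsulfonyl)propan-2-one | CC(C)=CCC/C(C)=C/CC1(CC(=O)CS(=O)(=O)c2ccccc2)C(OC)=CCC=C1OC | intermediate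
11 | 1-diazo-3-[1-geranyl-2,6-dimethoxycyclohexa-2,5-dien-1-yl]-1-(phenylsulfonyl)propan-2-one (achiral) | CC(C)=CCC/C(C)=C/CC1(CC(=O)C(=[N+]=[N-])S(=O)(=O)c2ccccc2)C(OC)=CCC=C1OC | intermediate
12 | tricyclic donor–acceptor cyclopropane: three-membered ring C5–C6–C9 cis-fused to cyclopentanone C1–C8–C7–C6–C9 and to ring A, methoxy on C9, phenylsulfonyl on C6, C2 enol ether | CC(C)=CCC/C(C)=C/C[C@]12CC(=O)[C@]3(S(=O)(=O)c4ccccc4)[C@H](CC=C1OC)[C@]23OC | intermediate
13 | 1-geranyl-2-methoxy-6-(phenylsulfonyl)bicyclo[3.3.1]non-2-ene-7,9-dione; C1 and C5 as in 30; sulfonyl group drawn equatorial (syn to C4), C6 epimerisable | CC(C)=CCC/C(C)=C/C[C@]12CC(=O)[C@H](S(=O)(=O)c3ccccc3)[C@H](CC=C1OC)C2=O | intermediate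
14 | 1-geranyl-2-methoxy-6-methyl-6-(phenylsulfonyl)bicyclo[3.3.1]non-2-ene-7,9-dione; methyl anti to C4 | CC(C)=CCC/C(C)=C/C[C@]12CC(=O)[C@](C)(S(=O)(=O)c3ccccc3)[C@H](CC=C1OC)C2=O | intermediate
15 | lithium C6=C7 enolate of the 6-methyl diketone | CC(C)=CCC/C(C)=C/C[C@]12CC(O[Li])=C(C)[C@H](CC=C1OC)C2=O | intermediate
16 | 1-geranyl-2-methoxy-6,6-dimethylbicyclo[3.3.1]non-2-ene-7,9-dione | CC(C)=CCC/C(C)=C/C[C@]12CC(=O)C(C)(C)[C@H](CC=C1OC)C2=O | intermediate
17 | 1-geranyl-2-methoxy-6,6-dimethyl-7-methylidenebicyclo[3.3.1]non-2-en-9-one | CC(C)=CCC/C(C)=C/C[C@]12CC(=C)C(C)(C)[C@H](CC=C1OC)C2=O | intermediate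
18 | 1-bromo-2-methylprop-1-ene | CC(C)=CBr | starting material
19 | B-alkyl-9-BBN adduct, boron on the endo C7–CH2 group | CC(C)=CCC/C(C)=C/C[C@]12C[C@H](CB3C4CCCC3CCC4)C(C)(C)[C@H](CC=C1OC)C2=O | intermediate
20 | 1-geranyl-2-methoxy-6,6-dimethyl-7-endo-prenylbicyclo[3.3.1]non-2-en-9-one | CC(C)=CCC/C(C)=C/C[C@]12C[C@H](CC=C(C)C)C(C)(C)[C@H](CC=C1OC)C2=O | intermediate
21 | 1-geranyl-2-methoxy-6,6-dimethyl-7-endo-prenylbicyclo[3.3.1]non-2-ene-4,9-dione | CC(C)=CCC/C(C)=C/C[C@]12C[C@H](CC=C(C)C)C(C)(C)[C@H](C(=O)C=C1OC)C2=O | intermediate
22 | prenyl bromide, 1-bromo-3-methylbut-2-ene | CC(C)=CCBr | starting material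
23 | C5 bridgehead lithium derivative of 21 | CC(C)=CCC/C(C)=C/C[C@]12C[C@H](CC=C(C)C)C(C)(C)[C@]([Li])(C(=O)C=C1OC)C2=O | intermediate
24 | 1-geranyl-2-methoxy-6,6-dimethyl-5,7-diprenylbicyclo[3.3.1]non-2-ene-4,9-dione; 7-prenyl endo | CC(C)=CCC/C(C)=C/C[C@]12C[C@H](CC=C(C)C)C(C)(C)[C@](CC=C(C)C)(C(=O)C=C1OC)C2=O | intermediate
25 | 3-hydroxybenzoic acid | O=C(O)c1cccc(O)c1 | starting material
26 | tert-butyldimethylsilyl 3-(tert-butyldimethylsilyloxy)benzoate | CC(C)(C)[Si](C)(C)OC(=O)c1cccc(O[Si](C)(C)C(C)(C)C)c1 | intermediate
27 | 3-(tert-butyldimethylsilyloxy)benzoyl chloride | CC(C)(C)[Si](C)(C)Oc1cccc(c1)C(Cl)=O | intermediate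
28 | C3 vinyllithium derivative of 24 | CC(C)=CCC/C(C)=C/C[C@]12C[C@H](CC=C(C)C)C(C)(C)[C@](CC=C(C)C)(C(=O)C([Li])=C1OC)C2=O | intermediate
29 | 3-[3-(tert-butyldimethylsilyloxy)benzoyl]-1-geranyl-2-methoxy-6,6-dimethyl-5,7-diprenylbicyclo[3.3.1]non-2-ene-4,9-dione | CC(C)=CCC/C(C)=C/C[C@]12C[C@H](CC=C(C)C)C(C)(C)[C@](CC=C(C)C)(C(=O)C(C(=O)c3cccc(O[Si](C)(C)C(C)(C)C)c3)=C1OC)C2=O | intermediate
30 | (1S,5S,7S)-1-geranyl-2-hydroxy-3-(3-hydroxybenzoyl)-6,6-dimethyl-5,7-diprenylbicyclo[3.3.1]non-2-ene-4,9-dione; 7-prenyl endo | CC(C)=CCC/C(C)=C/C[C@]12C[C@H](CC=C(C)C)C(C)(C)[C@](CC=C(C)C)(C(=O)C(C(=O)c3cccc(O)c3)=C1O)C2=O | target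

## Step count and least certain steps

Total: 16 steps. Longest linear sequence: 14 steps (steps 1–12, 15 and 16, from 1,3-dimethoxybenzene); steps 13 and 14 form a two-step side branch.

**Step 6 (key step).** The two enantiotopic enol ethers may be discriminated incompletely, because the centre being set (C1) is four atoms from the carbene and the competing transition states differ only in which methoxyvinyl arm faces the ligand. Material can also be lost by carbene insertion into the allylic C–H bonds of the geranyl CH2, or by hydrolysis of the C2 enol ether during the acid-promoted opening. Fallback: run the same cyclopropanation–fragmentation on 11 with achiral Cu(acac)2 in toluene, which gives 13 together with its mirror image, ent-13 F1, and separate the two by preparative chromatography on a chiral stationary phase. The route is rejoined at 13, with resolution in place of catalyst control.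

**Step 11.** Hydrogen abstraction may not be selective for C4: the allylic CH2 and CH3 groups of three trisubstituted alkenes compete, and over-oxidation of the electron-rich enol ether is possible. Fallback from 20, using only ionic reactions that single out the enol ether and then the enone:
- DDQ in wet CH2Cl2 with 2,6-lutidine abstracts hydride from C4 and, after loss of methanol, gives the C3=C4 enone F2.
- Weitz–Scheffer epoxidation (H2O2, NaOH, MeOH, 0 °C), which touches only the electron-poor alkene, gives the epoxy ketone F3.
- Pd(PPh3)4 (zerovalent palladium) with dppe in toluene isomerises F3 to the 2,4-diketone F4.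
- O-methylation with Me3SiCHN2 gives 21 and its regioisomeric enol ether F5, which is separated and hydrolysed back to F4.

The route is rejoined at 21.

**Step 9.** Competing or double olefination at C9 may occur, since both carbonyls are hindered and C9 is still open from the side of ring A. Fallback from 16, relying on the fact that only C7 can be enolised:
- KN(SiMe3)2 and PhNTf2 at −78 °C give the C7 enol triflate F6.
- Kumada–Corriu coupling with Me3SiCH2MgCl and Pd(PPh3)4 gives the allylsilane F7.
- SE2' protodesilylation with anhydrous camphorsulfonic acid in CH2Cl2 at −20 °C, quenched with Et3N, puts hydrogen on C8 and the double bond in the exocyclic position.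

The route is rejoined at 17.

**Step 8.** Electron transfer to the C9 ketone, protonation of enolate 15 before alkylation, or O-methylation would each lower the return of 16. Fallback from 14:
- SmI2 in THF–MeOH at −78 °C removes the sulfonyl group without reducing dialkyl ketones and gives the 6-monomethyl diketone F8.
- Me3SiCl, NaI and Et3N in MeCN under equilibrating conditions give the more substituted trimethylsilyl enol ether F9.
- Benzyltrimethylammonium fluoride and MeI alkylate F9 at C6.

The route is rejoined at 16.

**Step 3.** Bromine–lithium exchange or proton transfer between the basic lithium species 7 and the α-bromo ester may outrun substitution, and alkylation at a terminal carbon of the dienyl anion would give a conjugated diene. Fallback from 5, avoiding the α-halo ester: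
- The same lithium species 7 is quenched with ethylene oxide to give 2-(1-geranyl-2,6-dimethoxycyclohexa-2,5-dien-1-yl)ethanol F10.
- Parikh–Doering oxidation gives the aldehyde F11.
- Addition of LiCH2SO2Ph gives the β-hydroxy sulfone F12.
- Dess–Martin periodinane buffered with NaHCO3 oxidises F12 to the ketone.

The route is rejoined at 10.

## Further compounds

F1 | step 6 | ent-13, mirror image of the bicyclic β-keto sulfone | CC(C)=CCC/C(C)=C/C[C@@]12CC(=O)[C@@H](S(=O)(=O)c3ccccc3)[C@@H](CC=C1OC)C2=O
F2 | step 11 | 1-geranyl-6,6-dimethyl-7-endo-prenylbicyclo[3.3.1]non-3-ene-2,9-dione (C3=C4 enone) | CC(C)=CCC/C(C)=C/C[C@]12C[C@H](CC=C(C)C)C(C)(C)[C@H](C=CC1=O)C2=O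
F3 | step 11 | 3,4-epoxide of F2, oxygen on the exo face of ring A | CC(C)=CCC/C(C)=C/C[C@]12C[C@H](CC=C(C)C)C(C)(C)[C@H]([C@H]3O[C@H]3C1=O)C2=O
F4 | step 11 | 1-geranyl-6,6-dimethyl-7-endo-prenylbicyclo[3.3.1]nonane-2,4,9-trione | CC(C)=CCC/C(C)=C/C[C@]12C[C@H](CC=C(C)C)C(C)(C)[C@H](C(=O)CC1=O)C2=O
F5 | step 11 | 1-geranyl-4-methoxy-6,6-dimethyl-7-endo-prenylbicyclo[3.3.1]non-3-ene-2,9-dione (regioisomer of 21) | CC(C)=CCC/C(C)=C/C[C@]12C[C@H](CC=C(C)C)C(C)(C)[C@H](C(OC)=CC1=O)C2=O
F6 | step 9 | C7 enol triflate of 16 (C7=C8) | CC(C)=CCC/C(C)=C/C[C@]12C=C(OS(=O)(=O)C(F)(F)F)C(C)(C)[C@H](CC=C1OC)C2=O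
F7 | step 9 | 7-[(trimethylsilyl)methyl] C7=C8 alkene (allylsilane) | CC(C)=CCC/C(C)=C/C[C@]12C=C(C[Si](C)(C)C)C(C)(C)[C@H](CC=C1OC)C2=O
F8 | step 8 | 1-geranyl-2-methoxy-6-methylbicyclo[3.3.1]non-2-ene-7,9-dione, methyl syn to C4 (epimerisable) | CC(C)=CCC/C(C)=C/C[C@]12CC(=O)[C@H](C)[C@H](CC=C1OC)C2=O
F9 | step 8 | C6=C7 trimethylsilyl enol ether of F8 | CC(C)=CCC/C(C)=C/C[C@]12CC(O[Si](C)(C)C)=C(C)[C@H](CC=C1OC)C2=O
F10 | step 3 | 2-(1-geranyl-2,6-dimethoxycyclohexa-2,5-dien-1-yl)ethanol | CC(C)=CCC/C(C)=C/CC1(CCO)C(OC)=CCC=C1OC
F11 | step 3 | 2-(1-geranyl-2,6-dimethoxycyclohexa-2,5-dien-1-yl)acetaldehyde | CC(C)=CCC/C(C)=C/CC1(CC=O)C(OC)=CCC=C1OC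
F12 | step 3 | 1-(1-geranyl-2,6-dimethoxycyclohexa-2,5-dien-1-yl)-3-(phenylsulfonyl)propan-2-ol (racemic) | CC(C)=CCC/C(C)=C/CC1(CC(O)CS(=O)(=O)c2ccccc2)C(OC)=CCC=C1OC
A1 | alternative 1 | lactone-fused cyclohexene silyl enol ether | CC(C)=CCC/C(C)=C/CC1=C(O[Si](C)(C)C(C)(C)C)[C@@]2(CC=C(C)C)C(=O)OC[C@@]2(C)[C@@H](CC=C(C)C)C1
A2 | alternative 2 | bridged anhydride, 3-oxabicyclo[3.3.1]nonane-2,4,9-trione with C1 geranyl, C5 and C7 prenyl, C6 gem-dimethyl | CC(C)=CCC/C(C)=C/C[C@]12C[C@H](CC=C(C)C)C(C)(C)[C@](CC=C(C)C)(C(=O)OC1=O)C2=O
A3 | alternative 2 | 1-[3-(tert-butyldimethylsilyloxy)phenyl]ethanone | CC(=O)c1cccc(O[Si](C)(C)C(C)(C)C)c1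
A4 | alternative 2 | O-silyl target | CC(C)=CCC/C(C)=C/C[C@]12C[C@H](CC=C(C)C)C(C)(C)[C@](CC=C(C)C)(C(=O)C(C(=O)c3cccc(O[Si](C)(C)C(C)(C)C)c3)=C1O)C2=O
A5 | alternative 3 | hydrindane 2,3-epoxy alcohol (C1–C2 epoxide, C9 carbinol, C4 dioxolane) | CC(C)=CCC/C(C)=C/C[C@@]12O[C@@H]1CC3(OCCO3)[C@@]4(CC=C(C)C)C(C)(C)[C@@H](CC=C(C)C)C[C@@]24O
A6 | alternative 3 | bicyclo[3.3.1]nonan-9-one with C2 hydroxyl and C4 dioxolane | CC(C)=CCC/C(C)=C/C[C@]12C[C@H](CC=C(C)C)C(C)(C)[C@](CC=C(C)C)(C3(OCCO3)C[C@H]1O)C2=O
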